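**Retrosynthetic overview**
1. Achilleol A is cut into a C10 ring unit, a C5 linker and a C15 farnesyl unit; the last step only removes two sulfonyl groups from a C30 bis-sulfone.
2. Key disconnection C8–C9: the ring CH2 (C8) reacts as an α-sulfonyl carbanion (reversed polarity of a cyclogeranyl halide) with the allylic chloride end of the linker.
3. Second disconnection C12–C13 (tail-to-tail): the farnesyl α-sulfonyl anion reacts with the allylic acetate end of the same linker, in the same flask.
4. Ring order: the single cyclohexane ring is made first, on the C10 sulfone, by radical cyclisation of the (S)-6,7-epoxide. C3 comes from the epoxide and C7 is set cis to it by the chair transition state; no other ring is formed.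
5. Sources: geranyl bromide, farnesyl bromide, PhSO2Na and the five-carbon chloro-acetate.

Assumption: (2E)-4-chloro-3-methylbut-2-en-1-yl acetate (the five-carbon vitamin A building block) and the L-fructose-derived Shi ketone are treated as purchasable.
Atom labels follow squalene numbering: ring C2 (CMe2), C3 (CHOH), C4, C5, C6 (C=CH2), C7 (CH); chain C8 to C23.

**Route**

Step 1
Reactants: 1 geranyl bromide [(2E)-1-bromo-3,7-dimethylocta-2,6-diene]; 2 sodium benzenesulfinate (PhSO2Na)
Product: 3 geranyl phenyl sulfone {[(2E)-3,7-dimethylocta-2,6-dien-1-yl]sulfonyl}benzene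
Conditions: DMF, rt, 12 h
Reagents that add atoms: none
Why: SN2 S-alkylation of the sulfinate at the primary allylic bromide (sulfone synthesis by sulfinate alkylation) keeps the 2E geometry and installs the sulfonyl group that later makes C8 nucleophilic.

Step 2
Reactants: 3 geranyl phenyl sulfone
Product: 4 (S)-6,7-epoxygeranyl phenyl sulfone [(3S)-2,2-dimethyl-3-[(3E)-3-methyl-5-(phenylsulfonyl)pent-3-en-1-yl]oxirane]
Conditions: KHSO5 (Oxone), ent-Shi ketone (L-fructose-derived, 30 mol %), K2CO3, Bu4NHSO4 (cat.), MeCN–CH2(OMe)2–H2O (pH 10.5), 0 °C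
Reagents that add atoms: potassium peroxymonosulfate KHSO5, [K+].[O-]S(=O)(=O)OO
Why: Shi asymmetric epoxidation, in which the electrophilic chiral dioxirane attacks only the electron-rich 6,7-alkene (the 2,3-alkene is deactivated by the allylic sulfonyl group) through the spiro transition state; the L-series ketone gives the (S)-epoxide (the D-fructose ketone gives R), which fixes C3.

Step 3
Reactants: 4 (S)-6,7-epoxygeranyl phenyl sulfone
Product: 6 (1S,3R)-2,2-dimethyl-4-methylidene-3-[(phenylsulfonyl)methyl]cyclohexan-1-ol, via trimethylsilyl ether 5 (not isolated)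
Conditions: Cp2TiCl2 (20 mol %), Mn dust (8 equiv), Me3SiCl (4 equiv), 2,4,6-collidine (7 equiv), THF, rt; then K2CO3 (cat.), MeOH, rt; recrystallise
Reagents that add atoms: none
Why: Nugent–RajanBabu radical epoxide opening by catalytic Cp2TiCl (trivalent titanium) gives the tertiary β-titanoxy radical, which closes 6-endo onto the E-alkene through a chair with the O–Ti group and the CH2SO2Ph-bearing carbon both equatorial (cis-1,3, so C7 is R from the S-epoxide, C3 retained); a second Cp2TiCl traps the ring radical, β-hydride loss toward the methyl gives the exocyclic alkene, and methanolysis removes the silyl group.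

Step 4
Reactants: 7 (2E,6E)-farnesyl bromide [(2E,6E)-1-bromo-3,7,11-trimethyldodeca-2,6,10-triene]; 2 sodium benzenesulfinate (PhSO2Na)
Product: 8 (2E,6E)-farnesyl phenyl sulfone {[(2E,6E)-3,7,11-trimethyldodeca-2,6,10-trien-1-yl]sulfonyl}benzene
Conditions: DMF, rt, 12 h
Reagents that add atoms: none
Why: The same SN2 sulfinate S-alkylation as in step 1, with both E-alkenes untouched.

Step 5
Reactants: 6 (1S,3R)-2,2-dimethyl-4-methylidene-3-[(phenylsulfonyl)methyl]cyclohexan-1-ol; 8 (2E,6E)-farnesyl phenyl sulfone; 9 (2E)-4-chloro-3-methylbut-2-en-1-yl acetate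
Product: 13 (1S,3R)-2,2-dimethyl-4-methylidene-3-[(3E,7E,11E)-3,8,12,16-tetramethyl-1,6-bis(phenylsulfonyl)heptadeca-3,7,11,15-tetraen-1-yl]cyclohexan-1-ol, via dilithio dianion 10 (not isolated), via lithium alkoxide acetate 11 (not isolated), via lithiated farnesyl sulfone 12 (not isolated)
Conditions: 6, n-BuLi (2.05 equiv), THF, −78 °C; 9 (1.0 equiv), −78 → −20 °C; then 12 [from 8 (1.3 equiv), n-BuLi (1.3 equiv), THF, −78 °C], Pd(PPh3)4 (5 mol %), −20 °C → rt; H2O
Reagents that add atoms: none
Why: Julia-type α-sulfonyl carbanion alkylation followed in the same flask by Tsuji–Trost allylation: C8 and C13, both electrophilic carbons in the parent halides, react as sulfonyl-stabilised carbanions, first by SN2 at the allylic chloride of 9 (C8–C9, acetate spared as in the sulfone route to vitamin A) and then at the less hindered CH2 end of the π-allyl complex formed from the acetate and zerovalent palladium (C12–C13); all E-alkenes are carried in unchanged, C3 and C7 are untouched, and the two new CHSO2Ph centres are epimer mixtures that are erased in step 6.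

Step 6
Reactants: 13 the C30 hydroxy bis-sulfone
Product: 14 achilleol A [(1S,3R)-2,2-dimethyl-4-methylidene-3-[(3E,7E,11E)-3,8,12,16-tetramethylheptadeca-3,7,11,15-tetraen-1-yl]cyclohexan-1-ol]
Conditions: Li (excess), EtNH2–THF, −78 °C; then H2O
Reagents that add atoms: none
Why: Dissolving-metal reductive desulfonylation, as used in sulfone-based 1,5-diene syntheses, cleaves both C–S bonds by electron transfer and protonation at −78 °C, where isolated trisubstituted and 1,1-disubstituted alkenes are not reduced; the ring stereocentres are not involved.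

**Compound list**
1 | geranyl bromide, (2E)-1-bromo-3,7-dimethylocta-2,6-diene | CC(C)=CCC/C(C)=C/CBr | starting material
2 | sodium benzenesulfinate, PhSO2Na | [Na+].[O-]S(=O)c1ccccc1 | starting material
3 | geranyl phenyl sulfone, {[(2E)-3,7-dimethylocta-2,6-dien-1-yl]sulfonyl}benzene | CC(C)=CCC/C(C)=C/CS(=O)(=O)c1ccccc1 | intermediate
4 | (S)-6,7-epoxygeranyl phenyl sulfone, (3S)-2,2-dimethyl-3-[(3E)-3-methyl-5-(phenylsulfonyl)pent-3-en-1-yl]oxirane | CC1(C)O[C@H]1CC/C(C)=C/CS(=O)(=O)c1ccccc1 | intermediate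
5 | trimethylsilyl ether of 6, trimethyl({(1S,3R)-2,2-dimethyl-4-methylidene-3-[(phenylsulfonyl)methyl]cyclohexyl}oxy)silane | C=C1CC[C@H](O[Si](C)(C)C)C(C)(C)[C@@H]1CS(=O)(=O)c1ccccc1 | intermediate
6 | (1S,3R)-2,2-dimethyl-4-methylidene-3-[(phenylsulfonyl)methyl]cyclohexan-1-ol (OH and CH2SO2Ph cis) | C=C1CC[C@H](O)C(C)(C)[C@@H]1CS(=O)(=O)c1ccccc1 | intermediate
7 | (2E,6E)-farnesyl bromide, (2E,6E)-1-bromo-3,7,11-trimethyldodeca-2,6,10-triene | CC(C)=CCC/C(C)=C/CC/C(C)=C/CBr | starting material
8 | (2E,6E)-farnesyl phenyl sulfone, {[(2E,6E)-3,7,11-trimethyldodeca-2,6,10-trien-1-yl]sulfonyl}benzene | CC(C)=CCC/C(C)=C/CC/C(C)=C/CS(=O)(=O)c1ccccc1 | intermediate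
9 | (2E)-4-chloro-3-methylbut-2-en-1-yl acetate | CC(=O)OC/C=C(\C)CCl | starting material
10 | dilithio dianion of 6 (lithium alkoxide at C3, α-sulfonyl carbanion at C8) | [Li+].[Li+].C=C1CC[C@H]([O-])C(C)(C)[C@@H]1[CH-]S(=O)(=O)c1ccccc1 | intermediate
11 | lithium alkoxide of (1S,3R)-3-[(3E)-5-acetoxy-3-methyl-1-(phenylsulfonyl)pent-3-en-1-yl]-2,2-dimethyl-4-methylidenecyclohexan-1-ol (epimers at C8) | [Li+].C=C1CC[C@H]([O-])C(C)(C)[C@@H]1C(C/C(C)=C/COC(C)=O)S(=O)(=O)c1ccccc1 | intermediate
12 | lithio derivative of 8 (α-sulfonyl allyl anion at C13) | [Li+].CC(C)=CCC/C(C)=C/CC/C(C)=C/[CH-]S(=O)(=O)c1ccccc1 | intermediate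
13 | (1S,3R)-2,2-dimethyl-4-methylidene-3-[(3E,7E,11E)-3,8,12,16-tetramethyl-1,6-bis(phenylsulfonyl)heptadeca-3,7,11,15-tetraen-1-yl]cyclohexan-1-ol (epimers at both CHSO2Ph carbons) | C=C1CC[C@H](O)C(C)(C)[C@@H]1C(C/C(C)=C/CC(/C=C(\C)CC/C=C(\C)CCC=C(C)C)S(=O)(=O)c1ccccc1)S(=O)(=O)c1ccccc1 | intermediate
14 | achilleol A, (1S,3R)-2,2-dimethyl-4-methylidene-3-[(3E,7E,11E)-3,8,12,16-tetramethylheptadeca-3,7,11,15-tetraen-1-yl]cyclohexan-1-ol | C=C1CC[C@H](O)C(C)(C)[C@@H]1CC/C(C)=C/CC/C=C(\C)CC/C=C(\C)CCC=C(C)C | target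

**Step count and risks**
Total step count: 6. Longest linear sequence: 5 (steps 1, 2, 3, 5, 6 from geranyl bromide).

The three steps most likely to fail are steps 5, 6 and 3.

First, step 5. The basic dianion 10 may attack the acetate of 9, or the lithiated mono-sulfone 12 may react poorly with the π-allyl palladium complex or erode the E geometry. The fallback reverses the order and uses only SN2 chemistry, with no acetate and no palladium. It sets out from sulfone 8 and alcohol 6 and comes back at bis-sulfone 13. Lithio sulfone 12 (from 8, n-BuLi, THF, −78 °C) is added to an excess (3 equiv) of (E)-1,4-dibromo-2-methylbut-2-ene (BrC/C(C)=C/CBr). Attack at the less hindered CH2Br, the one remote from the methyl group, gives phenyl (2E,6E,10E)-1-bromo-2,7,11,15-tetramethylhexadeca-2,6,10,14-tetraen-5-yl sulfone F1. After chromatography, F1 is alkylated at −78 °C with dianion 10 (from 6 and 2 equiv n-BuLi) to give 13.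

Second, step 6. Lithium in ethylamine can protonate the allyl anion from the C13 sulfone at the wrong end, which moves the C14=C15 alkene or scrambles its geometry. The fallback removes the two sulfonyl groups by two different mechanisms. It sets out from 13 and comes back at 14. PdCl2(dppp) (5 mol %) with LiBHEt3 in THF at 0 °C removes only the allylic sulfonyl group, by hydride delivery to the less substituted end of the π-allyl palladium complex without alkene migration. This gives (1S,3R)-2,2-dimethyl-4-methylidene-3-[(3E,7E,11E)-3,8,12,16-tetramethyl-1-(phenylsulfonyl)heptadeca-3,7,11,15-tetraen-1-yl]cyclohexan-1-ol F2. Na(Hg) with Na2HPO4 in MeOH–THF at −20 °C then cleaves the remaining alkyl sulfone to give 14.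

Third, step 3. With the allylic sulfone in the substrate, a minor 5-exo closure followed by loss of a sulfonyl radical, or a poor exo/endo alkene ratio, could lower the yield. The fallback closes the ring in the acetate series and brings in sulfur afterwards. It sets out from geranyl bromide 1 and comes back at alcohol 6.
- 1 with KOAc in DMF gives geranyl acetate F3.
- ent-Shi epoxidation, as in step 2, gives (S)-6,7-epoxygeranyl acetate F4.
- Cyclisation with stoichiometric Cp2TiCl (from Cp2TiCl2 and Mn dust, THF, aqueous work-up) gives [(1R,3S)-3-hydroxy-2,2-dimethyl-6-methylidenecyclohexyl]methyl acetate F5.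
- K2CO3 in MeOH gives (1S,3R)-3-(hydroxymethyl)-2,2-dimethyl-4-methylidenecyclohexan-1-ol F6.
- PhSSPh with Bu3P, which reacts at the primary hydroxyl only, gives (1S,3R)-2,2-dimethyl-4-methylidene-3-[(phenylsulfanyl)methyl]cyclohexan-1-ol F7.
- (NH4)6Mo7O24 (cat.) with H2O2 in EtOH at 0 °C oxidises sulfur only and gives 6.

Further compounds
F1 | step 5 | phenyl (2E,6E,10E)-1-bromo-2,7,11,15-tetramethylhexadeca-2,6,10,14-tetraen-5-yl sulfone | BrC/C(C)=C/CC(/C=C(\C)CC/C=C(\C)CCC=C(C)C)S(=O)(=O)c1ccccc1
F2 | step 6 | (1S,3R)-2,2-dimethyl-4-methylidene-3-[(3E,7E,11E)-3,8,12,16-tetramethyl-1-(phenylsulfonyl)heptadeca-3,7,11,15-tetraen-1-yl]cyclohexan-1-ol | C=C1CC[C@H](O)C(C)(C)[C@@H]1C(C/C(C)=C/CC/C=C(\C)CC/C=C(\C)CCC=C(C)C)S(=O)(=O)c1ccccc1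
F3 | step 3 | geranyl acetate, (2E)-3,7-dimethylocta-2,6-dien-1-yl acetate | CC(C)=CCC/C(C)=C/COC(C)=O
F4 | step 3 | (S)-6,7-epoxygeranyl acetate, (2E)-5-[(2S)-3,3-dimethyloxiran-2-yl]-3-methylpent-2-en-1-yl acetate | CC1(C)O[C@H]1CC/C(C)=C/COC(C)=O
F5 | step 3 | [(1R,3S)-3-hydroxy-2,2-dimethyl-6-methylidenecyclohexyl]methyl acetate | C=C1CC[C@H](O)C(C)(C)[C@@H]1COC(C)=O
F6 | step 3 | (1S,3R)-3-(hydroxymethyl)-2,2-dimethyl-4-methylidenecyclohexan-1-ol | C=C1CC[C@H](O)C(C)(C)[C@@H]1CO
F7 | step 3 | (1S,3R)-2,2-dimethyl-4-methylidene-3-[(phenylsulfanyl)methyl]cyclohexan-1-ol | C=C1CC[C@H](O)C(C)(C)[C@@H]1CSc1ccccc1
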